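## Retrosynthetic overview
1. The target quinone comes from hydrolysis of its C1 dimethyl ketal. That ketal comes from three successive oxidative C–O bond formations (PhI(OAc)2/MeOH) on 2-docosylresorcinol in one flask. The ring–OMe and the new ring–carbonyl oxygen bonds are the key bonds.
2. Regiocontrol rests on a mirror-symmetric relay, 2-docosyl-4,6-dimethoxyresorcinol, whose last oxidation can give only one product.
3. 2-Docosylresorcinol comes from cleavage of both methyl ethers of 2-docosyl-1,3-dimethoxybenzene.
4. That ether comes from directed ortho-lithiation of 1,3-dimethoxybenzene and alkylation with 1-bromodocosane, the only C–C bond made.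
5. No ring is formed. The single six-membered ring is bought as the benzene ring of 1,3-dimethoxybenzene.

Assumption: the SMILES holds no stereocentre, so the target is achiral and there is no enantiomer to select, and its unbranched side chain is read as 22 carbons (docosyl, C29H50O4).

## Route

Step 1
Reactants: 1 1,3-dimethoxybenzene; 2 1-bromodocosane
Product: 4 2-docosyl-1,3-dimethoxybenzene, via (2,6-dimethoxyphenyl)lithium 3 (not isolated)
Conditions: 1 (1.3 equiv), n-BuLi (1.2 equiv), THF, 0 to 23 °C, 2 h; then 2 (1.0 equiv) in THF, 23 °C to reflux, 14 h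
Reagents that add atoms: none
Why: Directed ortho-metalation, in which both methoxy groups steer n-BuLi to C2, followed by SN2 alkylation of the aryllithium with an unhindered primary bromide; no stereocentre is formed.

Step 2
Reactants: 4 2-docosyl-1,3-dimethoxybenzene
Product: 6 2-docosylbenzene-1,3-diol, via 2-docosyl-3-methoxyphenol 5 (not isolated)
Conditions: 48% aq HBr, AcOH, reflux, 8 h; dilute with water, filter, recrystallise
Reagents that add atoms: none
Why: Acidic aryl methyl ether cleavage (protonation of the ether oxygen, then SN2 attack of bromide on the methyl group) is the standard way to free long-chain alkylresorcinols, and the saturated chain is inert to it; no stereocentre is formed.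

Step 3
Reactants: 6 2-docosylbenzene-1,3-diol
Product: 11 3-docosyl-2-hydroxy-5-methoxy-1,4-benzoquinone, via 2-docosyl-4-methoxyresorcinol 7 (not isolated), via 4,4-dimethyl monoketal 8 (not isolated), via 2-docosyl-4,6-dimethoxyresorcinol 9 (not isolated), via 6-methoxy monoketal 10 (not isolated)
Conditions: (a) PhI(OAc)2 (2.1 equiv), MeOH/CH2Cl2 1:1 (0.02 M), 0 to 23 °C, 1 h; (b) MeSO3H (0.2 equiv), 40 °C, 2 h; (c) PhI(OAc)2 (1.05 equiv), 0 °C, 30 min; (d) 2 M aq HCl, THF, 23 °C, 1 h
Reagents that add atoms: methanol (CO); water (O)
Why: Proposed new method: an iterative oxidative methoxylation that lifts a 2-alkylresorcinol by six electrons to the 2-hydroxy-5-methoxyquinone level, not yet shown on resorcinols; in resorcinol numbering (O on C1 and C3, chain on C2) the phenol exchanges acetate on the trivalent iodine of PhI(OAc)2, PhI leaves, and methanol traps the phenoxenium-type species para to O1 at C4, once to give 7 after rearomatisation and again, faster because 7 is a 4-methoxyphenol, to give ketal 8 (closest known type: PhI(OAc)2/MeOH oxidative dearomatisation of para-unsubstituted phenols to p-quinone monoketals); MeSO3H then ionises the ketal to an O-methyl oxocarbenium ion with charge on C4, C2 and C6, where attack of methanol at C4 or C2 is reversible but attack at C6 ends in irreversible enolisation to arene 9, while the competing Michael site C5 is switched off because the C1 carbonyl is tied up as a vinylogous acid with the C3 hydroxyl (closest known types: acid-promoted substitution of quinone monoacetals alpha to the carbonyl, and the acid rearrangement of quinone bisketals to 1,2,4-trimethoxybenzenes); 9 is mirror-symmetric, so the third oxidation can give only 10, whose ketal hydrolyses much faster than its vinylogous ester, delivering 11 with the new carbonyl oxygen from water, the methoxy group para to the hydroxyl-bearing carbon and the hindered hydroxyl next to the chain untouched; no stereocentre is formed.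

## Compound list
1 | 1,3-dimethoxybenzene | COc1cccc(OC)c1 | starting material
2 | 1-bromodocosane | CCCCCCCCCCCCCCCCCCCCCCBr | starting material
3 | (2,6-dimethoxyphenyl)lithium | [Li]c1c(OC)cccc1OC | intermediate
4 | 2-docosyl-1,3-dimethoxybenzene | CCCCCCCCCCCCCCCCCCCCCCc1c(OC)cccc1OC | intermediate
5 | 2-docosyl-3-methoxyphenol | CCCCCCCCCCCCCCCCCCCCCCc1c(O)cccc1OC | intermediate
6 | 2-docosylbenzene-1,3-diol (2-docosylresorcinol) | CCCCCCCCCCCCCCCCCCCCCCc1c(O)cccc1O | intermediate
7 | 2-docosyl-4-methoxybenzene-1,3-diol | CCCCCCCCCCCCCCCCCCCCCCc1c(O)ccc(OC)c1O | intermediate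
8 | 2-docosyl-3-hydroxy-4,4-dimethoxycyclohexa-2,5-dien-1-one | CCCCCCCCCCCCCCCCCCCCCCC1=C(O)C(OC)(OC)C=CC1=O | intermediate
9 | 2-docosyl-4,6-dimethoxybenzene-1,3-diol | CCCCCCCCCCCCCCCCCCCCCCc1c(O)c(OC)cc(OC)c1O | intermediate
10 | 2-docosyl-3-hydroxy-4,4,6-trimethoxycyclohexa-2,5-dien-1-one | CCCCCCCCCCCCCCCCCCCCCCC1=C(O)C(OC)(OC)C=C(OC)C1=O | intermediate
11 | 3-docosyl-2-hydroxy-5-methoxycyclohexa-2,5-diene-1,4-dione (achiral) | CCCCCCCCCCCCCCCCCCCCCCC1=C(O)C(=O)C=C(OC)C1=O | target

## Step count and risks
Total steps: 3. Longest linear sequence: 3.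

**Step 3 (the proposed new step).**
- Risks:
  - The first oxidation of a resorcinol is the slowest. It may also attack the chain-bearing carbon or give oligomers.
  - The acid-triggered change of 8 into 9 may stall, or may run Michael-wise to the 4,5-dimethoxy isomer.
  - Surplus PhI(OAc)2 could oxidise the enol carbon that carries the chain.
- Fallback, known chemistry only, sets out from 2 and comes back at 11. Kornblum oxidation of 2 (DMSO, NaHCO3, cat. NaI, 120 °C) gives docosanal F1. Organocatalytic three-component reductive alkylation follows, using bought 2,5-dihydroxy-1,4-benzoquinone (two-fold excess against double alkylation), F1 and Hantzsch ester (L-proline 20 mol %, CH2Cl2/EtOH, 23 °C). It runs through the Knoevenagel adduct 3-docosylidene-5-hydroxycyclohex-5-ene-1,2,4-trione F2, which takes up hydride to give 3-docosyl-2,5-dihydroxy-1,4-benzoquinone F3. Vinylogous Fischer etherification (MeOH, cat. H2SO4, reflux) then exchanges only the unhindered C5 hydroxyl, because addition of methanol at C2 is blocked by the chain. This gives 11.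

**Step 1.**
- Risks: SN2 attack of a doubly ortho-substituted aryllithium on a waxy bromide is slow. E2 elimination, lithium–bromine exchange and Wurtz coupling give C22 and C44 hydrocarbons that are hard to remove from 4.
- Fallback sets out from 3 and comes back at 4. Quenching 3 with I2 (THF, −78 °C) gives 2-iodo-1,3-dimethoxybenzene F4. Hydroboration of bought 1-docosene with 9-BBN-H (THF, 23 to 60 °C) gives 9-docosyl-9-borabicyclo[3.3.1]nonane F5. B-alkyl Suzuki–Miyaura coupling of F4 and F5 (PdCl2(dppf) 3 mol %, K3PO4, THF/DMF/H2O, 60 °C) gives 4. The C–C bond now comes from reductive elimination at divalent palladium, not from a substitution step.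

**Step 2.**
- Risks: the second ether cleavage can stop at 5 in the poorly mixed, waxy medium. Long heating in strong acid darkens the electron-rich diol.
- Fallback sets out from 2 and comes back at 6, avoiding methyl ethers altogether. Resorcinol with MOMCl (i-Pr2NEt, CH2Cl2, 0 to 23 °C) gives 1,3-bis(methoxymethoxy)benzene F6. n-BuLi (THF, 0 °C) gives [2,6-bis(methoxymethoxy)phenyl]lithium F7. Alkylation with 2 (THF, reflux) gives 2-docosyl-1,3-bis(methoxymethoxy)benzene F8. Mild acetal exchange (HCl, MeOH, 50 °C) frees 6.

## Further compounds
F1 | step 3 | docosanal | CCCCCCCCCCCCCCCCCCCCCC=O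
F2 | step 3 | 3-docosylidene-5-hydroxycyclohex-5-ene-1,2,4-trione (transient, alkene geometry of no consequence) | CCCCCCCCCCCCCCCCCCCCCC=C1C(=O)C(=O)C=C(O)C1=O
F3 | step 3 | 3-docosyl-2,5-dihydroxy-1,4-benzoquinone | CCCCCCCCCCCCCCCCCCCCCCC1=C(O)C(=O)C=C(O)C1=O
F4 | step 1 | 2-iodo-1,3-dimethoxybenzene | COc1cccc(OC)c1I
F5 | step 1 | 9-docosyl-9-borabicyclo[3.3.1]nonane | CCCCCCCCCCCCCCCCCCCCCCB1C2CCCC1CCC2
F6 | step 2 | 1,3-bis(methoxymethoxy)benzene | COCOc1cccc(OCOC)c1
F7 | step 2 | [2,6-bis(methoxymethoxy)phenyl]lithium | [Li]c1c(OCOC)cccc1OCOC
F8 | step 2 | 2-docosyl-1,3-bis(methoxymethoxy)benzene | CCCCCCCCCCCCCCCCCCCCCCc1c(OCOC)cccc1OCOC
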